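Ring A (C1–C2–C3–C4–C5–C10; numbering in the remark) is split into two three-carbon halves. C2–C3–C4 with its methyl group is methyl vinyl ketone. C1–C10–C5 is the allylic (ene) unit of a 2-methyl-methylenecyclohexane that already is ring B, with C8 and C9 set. One Lewis-acid operation joins the halves by two consecutive ene reactions, C1 to C2 and then C5 to C4. This creates quaternary C5 and a C4 carbinol that later becomes the C3=C4 double bond. The precursor is a monocyclic exocyclic alkene bearing an alkynyl handle. The hydroxycyclopentenone ester is unveiled last from a furan by oxidation and aldol closure.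

Key step: step 5

Remark on numbering:
- Ring A = C1, C2, C3, C4, C5, C10. Ring B = C5, C6, C7, C8, C9, C10.
- Methyl groups sit on C4, C5, C8 and C9. C11 is the CH2 on C8.
- The five-membered ring is C1′ (C–OH, CO2Me), C2′ (=CH), C3′ (C–OMe), C4′ (C=O), C5′ (CH bound to C11).
- β is the face of the C5 methyl group (in monocycles, the face of the alkynyl group on C8); α is the other face. Monocyclic compounds keep the ring B numbers.

Step 1
Reactants: 1 3-ethoxycyclohex-2-en-1-one; 2 ethynyl(triisopropyl)silane
Product: 4 3-[(triisopropylsilyl)ethynyl]cyclohex-2-en-1-one, via tertiary alcohol adduct 3 (not isolated)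
Conditions: 2, n-BuLi, THF, −78 °C; 1, −78 to 0 °C; then 1 M aq. HCl, rt
Reagents that add atoms: water, O
Why: 1,2-addition of the lithium acetylide to the vinylogous ester followed by acid hydrolysis with allylic transposition (Stork–Danheiser enone synthesis) should give the enynone, and no stereocentre is formed.

Step 2
Reactants: 4 3-[(triisopropylsilyl)ethynyl]cyclohex-2-en-1-one
Product: 6 (3S)-2,3-dimethyl-3-[(triisopropylsilyl)ethynyl]cyclohexan-1-one (both C2 epimers), via magnesium enolate 5 (not isolated)
Conditions: MeMgBr, Cu(OTf)2 (3 mol %), chiral hydroxyalkyl N-mesityl imidazolinium hexafluorophosphate (NHC precursor, 4 mol %), Et2O, −30 °C; then MeI, DMPU, −30 °C to rt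
Reagents that add atoms: methylmagnesium bromide, C[Mg]Br; iodomethane, CI
Why: copper–NHC-catalysed asymmetric conjugate addition of a Grignard reagent to a cyclic enynone is 1,4-selective and builds the propargylic quaternary centre C8, whose (S) configuration is fixed by the choice of ligand enantiomer; the regiodefined enolate 5 is then C-methylated at C9 (tandem conjugate addition–enolate alkylation) without useful control there, which step 3 corrects.

Step 3
Reactants: 6 (3S)-2,3-dimethyl-3-[(triisopropylsilyl)ethynyl]cyclohexan-1-one (both C2 epimers)
Product: 8 (2S,3S,6R)-2,3,6-trimethyl-3-[(triisopropylsilyl)ethynyl]cyclohexan-1-one, via epimer mixture 7 (not isolated)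
Conditions: LDA, THF, −78 °C; MeI, −78 to 0 °C; work-up; then NaOMe (cat.), MeOH, rt
Reagents that add atoms: iodomethane, CI
Why: kinetic deprotonation takes the unhindered C5 methylene (enolate alkylation), and base equilibration of both enolisable centres (thermodynamic epimerisation) should favour the chair with all three methyl groups equatorial and the slim alkynyl group axial, that is C9–CH3 cis to the alkyne and C5–CH3 cis to C9–CH3; the minor C9 epimer is removed by chromatography and equilibrated again.

Step 4
Reactants: 8 (2S,3S,6R)-2,3,6-trimethyl-3-[(triisopropylsilyl)ethynyl]cyclohexan-1-one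
Product: 9 triisopropyl{[(1S,2R,4R)-1,2,4-trimethyl-3-methylidenecyclohexyl]ethynyl}silane
Conditions: Ph3PCH3Br, KOt-Bu, toluene, 90 °C
Reagents that add atoms: methyltriphenylphosphonium bromide, C[P+](c1ccccc1)(c1ccccc1)c1ccccc1.[Br-]
Why: Wittig methylenation with the salt-free ylide at elevated temperature works on hindered 2,6-disubstituted cyclohexanones; the basic ylide cannot damage C9 and C5 because 8 is already the thermodynamic epimer, and the TIPS-alkyne is stable to alkoxide.

Step 5
Reactants: 9 triisopropyl{[(1S,2R,4R)-1,2,4-trimethyl-3-methylidenecyclohexyl]ethynyl}silane; 10 but-3-en-2-one (methyl vinyl ketone)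
Product: 12 octalin carbinol (C1=C10 double bond; C4 α-OH and β-CH3; C5 β-CH3; C8 α-CH3 and β-(triisopropylsilyl)ethynyl; C9 β-CH3), via ene adduct ketone 11 (not isolated)
Conditions: 10 (slow addition), MeAlCl2 (2.2 equiv), CH2Cl2, −78 to 0 °C; aq. HCl work-up
Reagents that add atoms: none
Why: MeAlCl2-bound methyl vinyl ketone is attacked at its terminal carbon (C2) by the exocyclic methylene carbon C1 of 9 while the axial C5 hydrogen moves to C3 (conjugate ene reaction), which gives ketone 11 with a tetrasubstituted C5=C10 double bond; the aluminium-bound carbonyl carbon C4 of 11 is then attacked by C5 (intramolecular carbonyl-ene reaction at its Prins-like, charge-separated end), a C1 proton is lost, and methane evolution from the Al–CH3 bond makes the sequence irreversible. The closest known reaction type is the alkylaluminium-halide-promoted sequential ene annulation of alkylidenecycloalkanes with acrolein or methyl vinyl ketone, which gives bicyclic homoallylic alcohols. Ring A closes as a six-membered ring through a chair-like array, 6-endo with respect to C5=C10, with the tether on C10 (type 2 topology), so that positive charge builds up on tertiary C10 and not on C5. C5 is controlled by C9: allylic strain with the C1 chain turns the C9 methyl group pseudoaxial on the β face, so C4 bonds to the α face and the C5 methyl group ends β, while at C4 the aluminium alkoxide takes the axial α position next to the developing charge at C10 (this centre is erased in step 8). The step needs hydrogen transfer from C5 and not from C9, bonding at C5 and not at C9 or C10, and an inert alkyne: C9–H is shielded by the neighbouring quaternary C8, bonding at C9 would place two quaternary carbons side by side, spiro closure at C10 would need a strained five-membered array, and the TIPS-capped alkyne is a far poorer nucleophile than a 1,1-disubstituted alkene. With the C9 methyl group pseudoaxial the C9 hydrogen lies near the alkene plane, so the proton is lost from C1 and the C9 stereocentre survives.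

Step 6
Reactants: 12 octalin carbinol; 13 methyl 4,5-dibromofuran-2-carboxylate
Product: 15 methyl 4-bromo-5-(alkynyl)furan-2-carboxylate (alkyne C5′≡C11 bound to C8 of the octalin carbinol), via terminal alkyne 14 (not isolated)
Conditions: TBAF, THF, rt; then 13, PdCl2(PPh3)2 (5 mol %), CuI (10 mol %), Et3N, degassed, 50 °C
Reagents that add atoms: none
Why: fluoride cleaves the alkynyl–silicon bond and alkyne 14 enters a Sonogashira coupling at the more electrophilic C5–Br next to the furan oxygen (site-selective oxidative addition), which keeps the C4–Br for step 9 and touches no stereocentre.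

Step 7
Reactants: 15 methyl 4-bromo-5-(alkynyl)furan-2-carboxylate
Product: 16 trans-decalin carbinol (C10 α-H; C11H2–C5′H2 chain to the bromofuran ester; other centres as in 12)
Conditions: H2 (50 bar), [Ir(cod)(PCy3)(py)]PF6 (10 mol %), CH2Cl2, rt
Reagents that add atoms: none
Why: homogeneous hydrogenation with the cationic iridium complex saturates the alkyne and, after binding to the axial α C4–OH (hydroxyl-directed hydrogenation), adds hydrogen to the α face of C1=C10, the β face being blocked by the C5 and C9 methyl groups, so that C10–H is α and the decalin trans; bromide, ester and furan should not be reduced.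

Step 8
Reactants: 16 trans-decalin carbinol
Product: 17 methyl 4-bromo-5-[2-(decalinyl)ethyl]furan-2-carboxylate with the C3=C4 double bond
Conditions: SOCl2, pyridine, 0 °C
Reagents that add atoms: none
Why: chlorosulfite formation and pyridine-induced anti elimination (E2 dehydration) of the axial tertiary C4–OH uses the antiperiplanar axial β hydrogen on C3 and should give the endocyclic trisubstituted C3=C4 alkene rather than the exocyclic one; C5 is quaternary, so no other ring alkene can form, and the electron-poor bromofuran is inert.

Step 9
Reactants: 17 methyl 4-bromo-5-[2-(decalinyl)ethyl]furan-2-carboxylate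
Product: 18 methyl 4-methoxy-5-[2-(decalinyl)ethyl]furan-2-carboxylate
Conditions: Pd2(dba)3 (2 mol %), tBuBrettPhos (5 mol %), NaOt-Bu, MeOH/1,4-dioxane, 50 °C
Reagents that add atoms: methanol, CO
Why: palladium-catalysed C–O cross-coupling of a heteroaryl bromide with methanol (Buchwald–Hartwig-type etherification) with a bulky biaryl phosphine installs the C3′ methoxy group; methoxide only exchanges the methyl ester with itself, and the hindered alkene does not interfere.

Step 10
Reactants: 18 methyl 4-methoxy-5-[2-(decalinyl)ethyl]furan-2-carboxylate
Product: 20 methyl 4-methoxy-2,5-dioxo-7-(decalinyl)hept-3-enoate (C1′ and C4′ carbonyl carbons cis on C2′=C3′), via furan endoperoxide 19 (not isolated)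
Conditions: O2, tetraphenylporphyrin (cat.), visible light, CH2Cl2, −78 °C; then Me2S, −78 °C to rt
Reagents that add atoms: dioxygen, O=O
Why: [4+2] cycloaddition of singlet oxygen to the donor-substituted furan gives 19, and sulfide reduction opens it to the cis-enedione (furan photooxygenation–reduction); the methoxyfuran should react faster than the hindered trisubstituted C3=C4 alkene if irradiation is stopped when 18 is consumed.

Step 11
Reactants: 20 methyl 4-methoxy-2,5-dioxo-7-(decalinyl)hept-3-enoate
Product: 21 dysidenone A
Conditions: quinine- or quinidine-derived N-[3,5-bis(trifluoromethyl)phenyl]squaramide (9-deoxy-9-epi series, 10 mol %) as the pseudoenantiomer that delivers 21, toluene, −20 °C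
Reagents that add atoms: none
Why: Proposed new method: the quinuclidine nitrogen enolises the C4′ ketone toward C5′ while the squaramide N–H bonds hold the C1′ keto ester, and C5′ adds to C1′ in a 5-(enolendo)-exo-trig aldol best viewed as a disrotatory six-electron closure of the U-shaped oxapentadienyl anion, so that the two outward groups C11H2 and CO2Me end cis and OH trans to C11 (relative configuration), while the chiral pocket selects one of the two disrotatory senses (absolute configuration at C1′ and C5′, which the remote decalin cannot control), and low temperature and short contact suppress retro-aldol equilibration; the closest known reaction types are the base-induced cyclisation of furan-derived cis-enediones to 4-hydroxycyclopent-2-enones and squaramide-catalysed enantioselective aldol additions to α-keto esters.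

Compound list
1 | 3-ethoxycyclohex-2-en-1-one | CCOC1=CC(=O)CCC1 | starting material
2 | ethynyl(triisopropyl)silane | C#C[Si](C(C)C)(C(C)C)C(C)C | starting material
3 | 3-ethoxy-1-[(triisopropylsilyl)ethynyl]cyclohex-2-en-1-ol (racemic adduct) | CCOC1=CC(O)(C#C[Si](C(C)C)(C(C)C)C(C)C)CCC1 | intermediate
4 | 3-[(triisopropylsilyl)ethynyl]cyclohex-2-en-1-one | O=C1C=C(C#C[Si](C(C)C)(C(C)C)C(C)C)CCC1 | intermediate
5 | bromomagnesium C9=C10 enolate of (S)-3-methyl-3-[(triisopropylsilyl)ethynyl]cyclohexanone | CC(C)[Si](C(C)C)(C(C)C)C#C[C@@]1(C)CCCC(O[Mg]Br)=C1 | intermediate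
6 | (3S)-2,3-dimethyl-3-[(triisopropylsilyl)ethynyl]cyclohexan-1-one, both C2 epimers | CC(C)[Si](C(C)C)(C(C)C)C#C[C@@]1(C)CCCC(=O)C1C | intermediate
7 | (3S)-2,3,6-trimethyl-3-[(triisopropylsilyl)ethynyl]cyclohexan-1-one, C2/C6 epimer mixture | CC(C)[Si](C(C)C)(C(C)C)C#C[C@@]1(C)CCC(C)C(=O)C1C | intermediate
8 | (2S,3S,6R)-2,3,6-trimethyl-3-[(triisopropylsilyl)ethynyl]cyclohexan-1-one | CC(C)[Si](C(C)C)(C(C)C)C#C[C@@]1(C)CC[C@@H](C)C(=O)[C@H]1C | intermediate
9 | triisopropyl{[(1S,2R,4R)-1,2,4-trimethyl-3-methylidenecyclohexyl]ethynyl}silane | CC(C)[Si](C(C)C)(C(C)C)C#C[C@@]1(C)CC[C@@H](C)C(=C)[C@H]1C | intermediate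
10 | but-3-en-2-one (methyl vinyl ketone) | C=CC(C)=O | starting material
11 | 4-(ring B cyclohexenyl)butan-2-one: C5=C10 alkene, chain C1–C4 on C10, C8 and C9 as in 9 | CC(C)[Si](C(C)C)(C(C)C)C#C[C@@]1(C)CCC(C)=C(CCCC(C)=O)[C@H]1C | intermediate
12 | octalin carbinol: C1=C10, C4 α-OH/β-CH3, C5 β-CH3, C8 α-CH3/β-alkynyl(TIPS), C9 β-CH3 | CC(C)[Si](C(C)C)(C(C)C)C#C[C@@]1(C)CC[C@]2(C)[C@](C)(O)CCC=C2[C@H]1C | intermediate
13 | methyl 4,5-dibromofuran-2-carboxylate | COC(=O)c1cc(Br)c(Br)o1 | starting material
14 | terminal alkyne of 12 (8β-ethynyl octalin carbinol) | C#C[C@@]1(C)CC[C@]2(C)[C@](C)(O)CCC=C2[C@H]1C | intermediate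
15 | methyl 4-bromo-5-(octalinylethynyl)furan-2-carboxylate | COC(=O)c1cc(Br)c(C#C[C@@]2(C)CC[C@]3(C)[C@](C)(O)CCC=C3[C@H]2C)o1 | intermediate
16 | methyl 4-bromo-5-[2-(trans-decalinyl)ethyl]furan-2-carboxylate, C4 carbinol, C10 α-H | COC(=O)c1cc(Br)c(CC[C@@]2(C)CC[C@]3(C)[C@](C)(O)CCC[C@H]3[C@H]2C)o1 | intermediate
17 | methyl 4-bromo-5-[2-(decalinyl)ethyl]furan-2-carboxylate, C3=C4 alkene | COC(=O)c1cc(Br)c(CC[C@@]2(C)CC[C@]3(C)C(C)=CCC[C@H]3[C@H]2C)o1 | intermediate
18 | methyl 4-methoxy-5-[2-(decalinyl)ethyl]furan-2-carboxylate | COC(=O)c1cc(OC)c(CC[C@@]2(C)CC[C@]3(C)C(C)=CCC[C@H]3[C@H]2C)o1 | intermediate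
19 | furan endoperoxide (2,3,7-trioxabicyclo[2.2.1]hept-5-ene, both faces) | COC(=O)C12C=C(OC)C(CC[C@@]3(C)CC[C@]4(C)C(C)=CCC[C@H]4[C@H]3C)(OO1)O2 | intermediate
20 | methyl 4-methoxy-2,5-dioxo-7-(decalinyl)hept-3-enoate, carbonyl carbons cis | COC(=O)C(=O)/C=C(/OC)C(=O)CC[C@@]1(C)CC[C@]2(C)C(C)=CCC[C@H]2[C@H]1C | intermediate
21 | dysidenone A | COC(=O)[C@]1(O)C=C(OC)C(=O)[C@@H]1C[C@@]1(C)CC[C@]2(C)C(C)=CCC[C@H]2[C@H]1C | target

Total step count: 11. Longest linear sequence: 11 steps (1 to 21).

Steps most likely to fail

1. Step 11. What may go wrong:
   - the catalyst may impose too little facial selectivity;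
   - enolisation by a tertiary amine may be slow;
   - retro-aldol equilibration or epimerisation at C5′ may erode the kinetic relative configuration.

   The fallback gives up catalyst control for known chemistry with separation and recycling. It sets out from 20, which is cyclised with a simple base (Et3N in CH2Cl2 or aqueous phosphate buffer), the established conversion of cis-enediones into 4-hydroxycyclopent-2-enones. This gives 21 beside the C1′,C5′-bis-epimer F1. The two are diastereomers and are separated by chromatography. F1 is returned to the same base, where retro-aldol opening and reclosure feed it back into the mixture. The fallback comes back to the route at 21.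

2. Step 5. What may go wrong:
   - hydrogen transfer from C9 instead of C5 in the first ene reaction;
   - polymerisation of the enone;
   - spiro closure at C10;
   - hydride or methyl shifts of the C10 cation;
   - loss of the C9 proton instead of a C1 proton, which step 7 could still correct, because syn addition of hydrogen to the α face restores the same C9 and C10 configuration.

   The fallback builds the chain by cross-coupling instead of an intermolecular ene reaction. It sets out from 8, which is deprotonated at the less hindered C5–H (KHMDS) and trapped with PhNTf2 to give enol triflate F2. Negishi coupling with [3-(2-methyl-1,3-dioxolan-2-yl)propyl]zinc bromide and PdCl2(dppf) gives ketal F3. Mild hydrolysis (PPTS, aqueous acetone) frees ketone 11, now isolated with an unambiguous C5=C10 double bond. A separate MeAlCl2-promoted carbonyl-ene closure gives 12, where the fallback comes back to the route.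

3. Step 7. What may go wrong:
   - the alkyne may deactivate the iridium catalyst;
   - the hindered C1=C10 alkene may stay unreduced or migrate.

   The fallback separates the two reductions and changes the mechanism of the second. It sets out from 15, whose alkyne alone is saturated with H2 and RhCl(PPh3)3 to give the octalin bromofuran F4. The ring alkene is then reduced by radical hydrogen-atom transfer (Mn(dpm)3, PhSiH3, t-BuOOH, i-PrOH). A hydrogen atom adds to C1, and the tertiary C10 radical takes up hydrogen to give the thermodynamically preferred trans-decalin. The fallback comes back to the route at 16.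

Further compounds
F1 | step 11 | C1′,C5′-bis-epimer of dysidenone A | COC(=O)[C@@]1(O)C=C(OC)C(=O)[C@H]1C[C@@]1(C)CC[C@]2(C)C(C)=CCC[C@H]2[C@H]1C
F2 | step 5 | C10 enol triflate of 8 (C5=C10 double bond) | CC(C)[Si](C(C)C)(C(C)C)C#C[C@@]1(C)CCC(C)=C(OS(=O)(=O)C(F)(F)F)[C@H]1C
F3 | step 5 | ethylene ketal of 11 | CC(C)[Si](C(C)C)(C(C)C)C#C[C@@]1(C)CCC(C)=C(CCCC2(C)OCCO2)[C@H]1C
F4 | step 7 | methyl 4-bromo-5-[2-(octalinyl)ethyl]furan-2-carboxylate (C1=C10 retained, C4 carbinol) | COC(=O)c1cc(Br)c(CC[C@@]2(C)CC[C@]3(C)[C@](C)(O)CCC=C3[C@H]2C)o1
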